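Readings and results stem from a simulated flask on assumed constants; the scatter is artificial.

No run here can tell target from over-reaction product, because neither was read. The runs do show how far starting material plus intermediate falls below the charge.

| flask | starting material | catalyst | remark | time |
|---|---|---|---|---|
| north-west | 0.35 M | 1.2 mM | run made earlier |  |
| south-east | 0.55 M | 1.2 mM | run made earlier |  |
| east | 0.25 M | 2.4 mM | run made earlier |  |
| flask | 0.25 M | 1.2 mM |  | 8.0 min |

| run | time / min | intermediate / % | starting material / % |
|---|---|---|---|
| north-west | 0.333 | 12 | 86 |
| north-west | 1.00 | 31 | 65 |
| north-west | 1.50 | 40 | 54 |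
| north-west | 2.50 | 55 | 36 |
| north-west | 4.00 | 64 | 20 |
| north-west | 5.00 | 71 | 13 |
| south-east | 0.417 | 13 | 84 |
| south-east | 0.667 | 18 | 77 |
| south-east | 1.00 | 31 | 68 |
| south-east | 2.00 | 49 | 48 |
| south-east | 3.00 | 56 | 32 |
| south-east | 5.00 | 71 | 17 |
| east | 0.417 | 19 | 87 |
| east | 0.667 | 23 | 76 |
| east | 1.33 | 37 | 55 |
| east | 2.50 | 49 | 38 |
| east | 5.00 | 54 | 11 |

(readings scatter by 2 percentage points)

- what may be going on: starting material -> intermediate; catalyst + intermediate -> catalyst + target; target -> over-reaction product

1. the intermediate in the flask at 8.0 min, as a percentage of the starting material charged
2. the starting material in the flask at 8.0 min, as a percentage of the starting material charged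
3. the target in the flask at 8.0 min, as a percentage of the starting material charged
4. the over-reaction product in the flask at 8.0 min, as a percentage of the starting material charged

I take it that starting material gives intermediate, the catalyst turns intermediate into target, and target goes on to over-reaction product. My zero of the scale is a shortfall D of nothing, where starting material plus intermediate equals the charge; D itself is target plus over-reaction product. At 5.00 min, D reads 16.0% in north-west and 12.0% in south-east, a gap that readings with a scatter of 2 percentage points can produce, so I see no effect of charge.

The east run has the flask's starting material but twice its catalyst. At the same time, D in east reads 35.0%, about twice that of north-west, and intermediate reads 54% in east against 71% in north-west.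

By trapezoids, the area under the intermediate curve is 2.38 min in north-west and 2.08 min in east. Pooling both runs gives a reading of κ, the shortfall gained per unit of catalyst and of intermediate-time: 64.9 L mol⁻¹ min⁻¹.

For the flask, κ times the catalyst is a pseudo-first-order constant of 0.0779 min⁻¹, a half-life of 8.90 min. That is longer than 8.0 min, so I expect intermediate to remain in the flask at that time. With 0.408 min⁻¹ for the first step, read from north-west, I reckon 61.6% intermediate and D of 34.6% in the flask.

The forecast says 61% intermediate, 3.5% starting material, 29% target and 6.5% over-reaction product, with the split as “I guess modest over-reaction, roughly a fifth of the total”.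

The flask gives 64.3% intermediate, 4.46% starting material, 3.86% target and 27.4% over-reaction product.

    starting material → intermediate (k = 0.00648 s⁻¹)
    catalyst + intermediate → catalyst + target (k = 0.971 L mol⁻¹ s⁻¹)
    target → over-reaction product (k = 0.0199 s⁻¹)

The forecast parts from the flask on the split. Target's half-life by its own step is 0.58 min, short against 8.0 min. Feeding target at κ times catalyst times the flask's intermediate, against that half-life, balances at 4.19% target, beside the 3.86% found.

With 0.0048 M catalyst in the neighbour flask, κ gives 0.312 min⁻¹ and 18.8% intermediate at 8.00 min. The computed neighbour holds 22.1%.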